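**Retrosynthetic overview**

- Last ring: the ε-lactone comes from a Baeyer–Villiger ring expansion (six to seven) of an α-methylidene cyclohexanone bridged inside the macrocycle. The quaternary carbon migrates with retention and becomes the tertiary lactone C–O centre.
- The tetrahydrofuran is closed just before that by transannular 5-exo opening of an (S,S)-trisubstituted epoxide by the allylic hydroxyl.
- The 14-membered carbocycle is closed by a nickel-catalysed, exo-selective reductive ynal cyclisation, which makes the C–C bond next to the 1,1-disubstituted alkene.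
- The quaternary centre comes from a Morita–Baylis–Hillman coupling of a 5-substituted cyclohexenone with pent-4-ynal, then conjugate reduction and enolate methylation. The cyclohexenone is made by an organocatalytic Michael/aldol annulation of an acetoacetate with a dienal built from pent-4-yn-1-ol, allyl bromide and crotonaldehyde.
- Ring order: cyclohexenone, then 14-membered carbocycle, then tetrahydrofuran, then ring expansion to the lactone.

**Assumption and labels**

- Pent-4-ynal is taken as a purchased starting material.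
- Skeletal labels are those of the target: C1 (ring CH bonded to C2, C14, C15); C2 (CH2); C3 (CHOAc); C4 (C–Me on the tetrahydrofuran); C5, C6 (CH2); C7 (tetrahydrofuran CH); C8 (=CH2); C9, C10 (CH2); C11 (CHOAc); C12 (C–Me carrying the lactone oxygen); C13, C14 (CH2); C15 (=CH2); C16 (C=O).
- Bridged macrocycles are named as bicyclo[10.2.2]hexadecanes with the same locants: C1 and C12 are bridgeheads, C15 sits on C1 and C16 on C12.

**Route**

Step 1
Reactants: 1 pent-4-yn-1-ol; 2 3-bromoprop-1-ene (allyl bromide)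
Product: 4 (4E)-4-methylocta-4,7-dien-1-ol, via alkenylalane 3 (not isolated)
Conditions: Me3Al (3 equiv), Cp2ZrCl2 (0.25 equiv), CH2Cl2, 0 °C to rt; then 2, Pd(PPh3)4 (3 mol%), THF, rt; aqueous work-up
Reagents that add atoms: trimethylaluminium, C[Al](C)C
Why: Zirconium-catalysed syn-carboalumination (Negishi) puts the methyl on the internal alkyne carbon, and palladium-catalysed allylation of the alkenylalane with retention fixes the (E)-trisubstituted C3=C4 alkene.

Step 2
Reactants: 4 (4E)-4-methylocta-4,7-dien-1-ol; 5 (2E)-but-2-enal (crotonaldehyde)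
Product: 6 (2E,5E)-9-hydroxy-6-methylnona-2,5-dienal
Conditions: second-generation Hoveyda–Grubbs catalyst RuCl2(H2IMes)(=CH-C6H4-2-O-i-Pr) (3 mol%), 5 (5 equiv), CH2Cl2, 40 °C
Reagents that add atoms: none
Why: Olefin cross-metathesis of the terminal alkene with excess crotonaldehyde gives the (E)-enal, while the trisubstituted alkene does not react.

Step 3
Reactants: 7 4-methylideneoxetan-2-one (diketene); 8 prop-2-en-1-ol (allyl alcohol)
Product: 9 prop-2-en-1-yl 3-oxobutanoate (allyl acetoacetate)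
Conditions: NaOAc (cat.), neat, 60–80 °C
Reagents that add atoms: none
Why: Acylation of the alcohol by diketene (ring-opening alcoholysis) gives the acetoacetate cleanly.

Step 4
Reactants: 6 (2E,5E)-9-hydroxy-6-methylnona-2,5-dienal; 9 prop-2-en-1-yl 3-oxobutanoate
Product: 11 (5R)-5-[(2E)-6-hydroxy-3-methylhex-2-en-1-yl]cyclohex-2-en-1-one, via Michael adduct 10 (not isolated)
Conditions: (R)-2-[diphenyl(trimethylsilyloxy)methyl]pyrrolidine (10 mol%), PhCO2H (10 mol%), toluene, −20 to 0 °C; then Pd(PPh3)4 (3 mol%), morpholine (1.5 equiv), THF, rt to 40 °C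
Reagents that add atoms: none
Why: Iminium-catalysed Michael addition of the β-ketoester (Jørgensen–Hayashi catalyst) sets C1 as R because the (R)-catalyst shields one face of the enal; deallylation–decarboxylation with zerovalent palladium and amine-promoted aldol condensation then close the cyclohexenone without strong acid, and the addition is run cold with an acid co-catalyst so that it outpaces γ-deprotonation of the skipped diene.

Step 5
Reactants: 11 (5R)-5-[(2E)-6-hydroxy-3-methylhex-2-en-1-yl]cyclohex-2-en-1-one; 12 pent-4-ynal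
Product: 13 (5S)-5-[(2E)-6-hydroxy-3-methylhex-2-en-1-yl]-2-[(1R)-1-hydroxypent-4-yn-1-yl]cyclohex-2-en-1-one
Conditions: PEt3 (1 equiv), (S)-3,3′-bis[3,5-bis(trifluoromethyl)phenyl]-5,5′,6,6′,7,7′,8,8′-octahydro-1,1′-bi-2-naphthol (10 mol%), 12 (3 equiv), THF, −10 °C, 48 h
Reagents that add atoms: none
Why: Asymmetric Morita–Baylis–Hillman reaction forms C11–C12, and the chiral Brønsted acid bound to the phosphonium enolate sets C11 as R under catalyst control (the acid antipode that gives the 1R carbinol is used, checked by Mosher analysis; the ring descriptor changes to 5S only through ligand priorities).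

Step 6
Reactants: 13 (5S)-5-[(2E)-6-hydroxy-3-methylhex-2-en-1-yl]-2-[(1R)-1-hydroxypent-4-yn-1-yl]cyclohex-2-en-1-one
Product: 14 (5S)-5-[(2E)-3-methyl-6-(triethylsilyloxy)hex-2-en-1-yl]-2-[(1R)-1-(triethylsilyloxy)pent-4-yn-1-yl]cyclohex-2-en-1-one
Conditions: Et3SiCl (2.5 equiv), imidazole (4 equiv), DMAP (cat.), CH2Cl2, 0 °C to rt
Reagents that add atoms: chlorotriethylsilane, CC[Si](Cl)(CC)CC
Why: Silylation of both hydroxyls; triethylsilyl is chosen because the primary ether can later be oxidised directly to the aldehyde and both ethers can be removed together.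

Step 7
Reactants: 14 (5S)-5-[(2E)-3-methyl-6-(triethylsilyloxy)hex-2-en-1-yl]-2-[(1R)-1-(triethylsilyloxy)pent-4-yn-1-yl]cyclohex-2-en-1-one
Product: 16 (2R,5R)-2-methyl-5-[(2E)-3-methyl-6-(triethylsilyloxy)hex-2-en-1-yl]-2-[(1R)-1-(triethylsilyloxy)pent-4-yn-1-yl]cyclohexan-1-one, via lithium enolate 15 (not isolated)
Conditions: LiBH(s-Bu)3 (1.1 equiv), THF, −78 °C; then MeI (5 equiv), HMPA (4 equiv), −78 to −30 °C
Reagents that add atoms: iodomethane, CI
Why: Reductive alkylation: 1,4-hydride addition gives the C12 enolate regiospecifically, and methyl iodide enters axially, cis to the equatorial C1 side chain and anti to the C10 arm of the H-eclipsed silyloxyalkyl group, which sets the C12 quaternary centre as R.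

Step 8
Reactants: 16 (2R,5R)-2-methyl-5-[(2E)-3-methyl-6-(triethylsilyloxy)hex-2-en-1-yl]-2-[(1R)-1-(triethylsilyloxy)pent-4-yn-1-yl]cyclohexan-1-one
Product: 17 (2R,5R)-2-methyl-5-({(2S,3S)-3-methyl-3-[3-(triethylsilyloxy)propyl]oxiran-2-yl}methyl)-2-[(1R)-1-(triethylsilyloxy)pent-4-yn-1-yl]cyclohexan-1-one
Conditions: L-fructose-derived Shi ketone (30 mol%), KHSO5 (as Oxone, 2KHSO5·KHSO4·K2SO4), K2CO3, Bu4NHSO4, MeCN–CH2(OMe)2 / aq. Na2B4O7–Na2EDTA buffer, 0 °C
Reagents that add atoms: potassium peroxymonosulfate, OOS(=O)(=O)[O-].[K+]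
Why: Shi asymmetric epoxidation oxidises only the electron-rich trisubstituted alkene and gives the (3S,4S)-epoxide under reagent control on an acyclic chain; the alkyne, ketone and silyl ethers are inert.

Step 9
Reactants: 17 (2R,5R)-2-methyl-5-({(2S,3S)-3-methyl-3-[3-(triethylsilyloxy)propyl]oxiran-2-yl}methyl)-2-[(1R)-1-(triethylsilyloxy)pent-4-yn-1-yl]cyclohexan-1-one
Product: 18 3-[(2S,3S)-2-methyl-3-({(1R,4R)-4-methyl-3-oxo-4-[(1R)-1-(triethylsilyloxy)pent-4-yn-1-yl]cyclohexyl}methyl)oxiran-2-yl]propanal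
Conditions: (COCl)2 (4 equiv), DMSO (8 equiv), CH2Cl2, −78 to −35 °C; then Et3N, to 0 °C
Reagents that add atoms: none
Why: Swern conditions convert a primary triethylsilyl ether directly into the aldehyde, while the hindered secondary silyl ether and the epoxide survive.

Step 10
Reactants: 18 3-[(2S,3S)-2-methyl-3-({(1R,4R)-4-methyl-3-oxo-4-[(1R)-1-(triethylsilyloxy)pent-4-yn-1-yl]cyclohexyl}methyl)oxiran-2-yl]propanal
Product: 19 (1R,3S,4S,7S,11R,12R)-3,4-epoxy-4,12-dimethyl-8-methylidene-7,11-bis(triethylsilyloxy)bicyclo[10.2.2]hexadecan-16-one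
Conditions: Ni(cod)2 (20 mol%), 1,3-bis(2,6-diisopropylphenyl)-4,5-diphenylimidazol-2-ylidene (20 mol%), Et3SiH (3 equiv), THF, rt, slow addition of 18 to 2 mM
Reagents that add atoms: triethylsilane, CC[SiH](CC)CC
Why: Nickel-catalysed reductive aldehyde–alkyne macrocyclisation (oxidative cyclisation, then Si–H σ-bond metathesis) closes the 14-membered ring; the bulky carbene directs C–C formation to the internal alkyne carbon, giving the exocyclic methylidene, and C7 is set by the macrocyclic transition state (7S expected, substrate control, to be verified).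

Step 11
Reactants: 19 (1R,3S,4S,7S,11R,12R)-3,4-epoxy-4,12-dimethyl-8-methylidene-7,11-bis(triethylsilyloxy)bicyclo[10.2.2]hexadecan-16-one
Product: 21 (1R,3S,4R,7S,11R,12R)-4,7-epoxy-3,11-dihydroxy-4,12-dimethyl-8-methylidenebicyclo[10.2.2]hexadecan-16-one, via diol epoxide 20 (not isolated)
Conditions: Bu4NF, AcOH (1:1, 3 equiv), THF, 0 °C to rt; then CSA (10 mol%), CH2Cl2, 0 °C
Reagents that add atoms: none
Why: Buffered fluoride removes both silyl ethers, and acid-catalysed transannular 5-exo epoxide opening by the C7 hydroxyl (SN2, inversion at C4, retention at C3) gives the 2,5-cis tetrahydrofuran with 3S and 4R.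

Step 12
Reactants: 21 (1R,3S,4R,7S,11R,12R)-4,7-epoxy-3,11-dihydroxy-4,12-dimethyl-8-methylidenebicyclo[10.2.2]hexadecan-16-one
Product: 22 (1R,3S,4R,7S,11R,12R)-4,7-epoxy-4,12-dimethyl-8-methylidene-16-oxobicyclo[10.2.2]hexadecane-3,11-diyl diacetate
Conditions: Ac2O, pyridine, DMAP (cat.), CH2Cl2, rt
Reagents that add atoms: acetic anhydride, CC(=O)OC(C)=O
Why: DMAP-catalysed acetylation installs both acetates of the target and blocks retro-aldol cleavage of the β-hydroxy ketone.

Step 13
Reactants: 22 (1R,3S,4R,7S,11R,12R)-4,7-epoxy-4,12-dimethyl-8-methylidene-16-oxobicyclo[10.2.2]hexadecane-3,11-diyl diacetate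
Product: 23 (1R,3S,4R,7S,11R,12R)-4,7-epoxy-4,12-dimethyl-8,15-dimethylidene-16-oxobicyclo[10.2.2]hexadecane-3,11-diyl diacetate
Conditions: (CH2O)n, N-methylanilinium trifluoroacetate, THF, reflux
Reagents that add atoms: paraformaldehyde (formaldehyde), C=O
Why: Mannich condensation–elimination (α-methylenation) can only occur at C15, the sole enolisable position, under weakly acidic conditions that leave the acetates untouched.

Step 14
Reactants: 23 (1R,3S,4R,7S,11R,12R)-4,7-epoxy-4,12-dimethyl-8,15-dimethylidene-16-oxobicyclo[10.2.2]hexadecane-3,11-diyl diacetate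
Product: 24 granosolide B
Conditions: Me3SiOOSiMe3 (2.5 equiv), SnCl4 (0.3 equiv), (±)-trans-1,2-bis(trifluoromethanesulfonamido)cyclohexane (0.3 equiv), 4 Å MS, CH2Cl2, −20 to 0 °C
Reagents that add atoms: bis(trimethylsilyl) peroxide, C[Si](C)(C)OO[Si](C)(C)C
Why: Proposed new method: Baeyer–Villiger ring expansion of an α-methylidene ketone to the α-methylene ε-lactone; the tin Lewis acid activates the hindered C16 carbonyl, the silyl peroxide adds 1,2 to give a silylated Criegee adduct, and the tertiary C12–C16 bond (better able to carry positive charge than the sp2 C15 and antiperiplanar to O–O) migrates with retention, so C12 becomes the (12R) lactone C–O centre and the ring grows from six to seven; the non-basic medium disfavours conjugate (Weitz–Scheffer) epoxidation of the enone, and with no peracid present the C8 methylidene, the acetates and the tetrahydrofuran are left alone; the closest known chemistry is the Lewis-acid/bis(silyl) peroxide Baeyer–Villiger oxidation of saturated α-branched cyclohexanones in the presence of alkenes, which has not been shown on α-methylidene ketones.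

**Compound list**

1 | pent-4-yn-1-ol | C#CCCCO | starting material
2 | 3-bromoprop-1-ene (allyl bromide) | C=CCBr | starting material
3 | dimethyl[(1E)-5-(dimethylalumanyloxy)-2-methylpent-1-en-1-yl]alumane (alkenylalane, not isolated) | C[Al](C)/C=C(\C)CCCO[Al](C)C | intermediate
4 | (4E)-4-methylocta-4,7-dien-1-ol | OCCC/C(C)=C/CC=C | intermediate
5 | (2E)-but-2-enal (crotonaldehyde) | C/C=C/C=O | starting material
6 | (2E,5E)-9-hydroxy-6-methylnona-2,5-dienal | O=C/C=C/C/C=C(\C)CCCO | intermediate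
7 | 4-methylideneoxetan-2-one (diketene) | C=C1CC(=O)O1 | starting material
8 | prop-2-en-1-ol (allyl alcohol) | C=CCO | starting material
9 | prop-2-en-1-yl 3-oxobutanoate (allyl acetoacetate) | CC(=O)CC(=O)OCC=C | intermediate
10 | prop-2-en-1-yl (3S,5E)-2-acetyl-9-hydroxy-6-methyl-3-(2-oxoethyl)non-5-enoate (Michael adduct, C2 epimers, not isolated) | CC(=O)C(C(=O)OCC=C)[C@H](CC=O)C/C=C(\C)CCCO | intermediate
11 | (5R)-5-[(2E)-6-hydroxy-3-methylhex-2-en-1-yl]cyclohex-2-en-1-one | O=C1C=CC[C@H](C/C=C(\C)CCCO)C1 | intermediate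
12 | pent-4-ynal | C#CCCC=O | starting material
13 | (5S)-5-[(2E)-6-hydroxy-3-methylhex-2-en-1-yl]-2-[(1R)-1-hydroxypent-4-yn-1-yl]cyclohex-2-en-1-one | O=C1C([C@H](O)CCC#C)=CC[C@H](C/C=C(\C)CCCO)C1 | intermediate
14 | (5S)-5-[(2E)-3-methyl-6-(triethylsilyloxy)hex-2-en-1-yl]-2-[(1R)-1-(triethylsilyloxy)pent-4-yn-1-yl]cyclohex-2-en-1-one | O=C1C([C@H](O[Si](CC)(CC)CC)CCC#C)=CC[C@H](C/C=C(\C)CCCO[Si](CC)(CC)CC)C1 | intermediate
15 | lithium (5R)-5-[(2E)-3-methyl-6-(triethylsilyloxy)hex-2-en-1-yl]-2-[(1R)-1-(triethylsilyloxy)pent-4-yn-1-yl]cyclohex-1-en-1-olate (not isolated) | [Li]OC1=C([C@H](O[Si](CC)(CC)CC)CCC#C)CC[C@H](C/C=C(\C)CCCO[Si](CC)(CC)CC)C1 | intermediate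
16 | (2R,5R)-2-methyl-5-[(2E)-3-methyl-6-(triethylsilyloxy)hex-2-en-1-yl]-2-[(1R)-1-(triethylsilyloxy)pent-4-yn-1-yl]cyclohexan-1-one | C1C(=O)[C@](C)(CC[C@@H]1C/C=C(\C)CCCO[Si](CC)(CC)CC)[C@H](O[Si](CC)(CC)CC)CCC#C | intermediate
17 | (2R,5R)-2-methyl-5-({(2S,3S)-3-methyl-3-[3-(triethylsilyloxy)propyl]oxiran-2-yl}methyl)-2-[(1R)-1-(triethylsilyloxy)pent-4-yn-1-yl]cyclohexan-1-one | C1C(=O)[C@](C)(CC[C@@H]1C[C@@H]2O[C@@]2(C)CCCO[Si](CC)(CC)CC)[C@H](O[Si](CC)(CC)CC)CCC#C | intermediate
18 | 3-[(2S,3S)-2-methyl-3-({(1R,4R)-4-methyl-3-oxo-4-[(1R)-1-(triethylsilyloxy)pent-4-yn-1-yl]cyclohexyl}methyl)oxiran-2-yl]propanal | C1C(=O)[C@](C)(CC[C@@H]1C[C@@H]2O[C@@]2(C)CCC=O)[C@H](O[Si](CC)(CC)CC)CCC#C | intermediate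
19 | (1R,3S,4S,7S,11R,12R)-3,4-epoxy-4,12-dimethyl-8-methylidene-7,11-bis(triethylsilyloxy)bicyclo[10.2.2]hexadecan-16-one | C1C(=O)[C@]2(C)CC[C@@H]1C[C@@H]3O[C@@]3(C)CC[C@H](O[Si](CC)(CC)CC)C(=C)CC[C@H]2O[Si](CC)(CC)CC | intermediate
20 | (1R,3S,4S,7S,11R,12R)-3,4-epoxy-7,11-dihydroxy-4,12-dimethyl-8-methylidenebicyclo[10.2.2]hexadecan-16-one (diol epoxide, not isolated) | C1C(=O)[C@]2(C)CC[C@@H]1C[C@@H]3O[C@@]3(C)CC[C@H](O)C(=C)CC[C@H]2O | intermediate
21 | (1R,3S,4R,7S,11R,12R)-4,7-epoxy-3,11-dihydroxy-4,12-dimethyl-8-methylidenebicyclo[10.2.2]hexadecan-16-one | C1C(=O)[C@]2(C)CC[C@@H]1C[C@H](O)[C@@]1(C)CC[C@H](O1)C(=C)CC[C@H]2O | intermediate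
22 | (1R,3S,4R,7S,11R,12R)-4,7-epoxy-4,12-dimethyl-8-methylidene-16-oxobicyclo[10.2.2]hexadecane-3,11-diyl diacetate | C1C(=O)[C@]2(C)CC[C@@H]1C[C@H](OC(C)=O)[C@@]1(C)CC[C@H](O1)C(=C)CC[C@H]2OC(C)=O | intermediate
23 | (1R,3S,4R,7S,11R,12R)-4,7-epoxy-4,12-dimethyl-8,15-dimethylidene-16-oxobicyclo[10.2.2]hexadecane-3,11-diyl diacetate | C=C1C(=O)[C@]2(C)CC[C@@H]1C[C@H](OC(C)=O)[C@@]1(C)CC[C@H](O1)C(=C)CC[C@H]2OC(C)=O | intermediate
24 | granosolide B | C=C1C(=O)O[C@]2(C)CC[C@@H]1C[C@H](OC(C)=O)[C@@]1(C)CC[C@H](O1)C(=C)CC[C@H]2OC(C)=O | target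

**Step count and risks**

Total: 14 steps. Longest linear sequence: 13 steps (1, 2, 4–14); step 3 is a one-step side branch.

The three steps most likely to fail are steps 7, 10 and 14.

- **Reductive methylation (step 7).** The β-silyloxy enolate 15 can lose silanolate before it is alkylated, and facial control at C12 rests on two modest biases (axial attack and the conformation of the silyloxyalkyl group). The fallback sets out from 14 and avoids a free enolate. LiBH(s-Bu)3 in THF at −78 °C followed by Me3SiCl gives the trimethylsilyl enol ether F1. Et2Zn/CH2I2 (1.2 equiv, CH2Cl2, −20 °C) cyclopropanates the electron-rich enol ether in a concerted, ether-directed Simmons–Smith reaction (syn to the C11 oxygen, anti to the C10 arm) and gives the siloxycyclopropane F2. K2CO3 in MeOH then removes the trimethylsilyl group and opens the cyclopropanol at its CH2–C16 bond (Conia methylation). This comes back to the route at 16.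

- **Nickel macrocyclisation (step 10).** The C7 configuration is only substrate-controlled, and the ring being closed is bridged by the cyclohexanone. If 19 forms as a C7 epimer mixture, the fallback sets out from 19. One equivalent of buffered Bu4NF/AcOH at −20 °C removes the less hindered allylic silyl ether to give the C7 alcohol F3. Dess–Martin periodinane with NaHCO3 gives the enone F4. (R)-2-methyl-CBS-oxazaborolidine with catecholborane at −78 °C reduces it under reagent control to the (7S)-alcohol F5. The conditions of step 11 then remove the remaining silyl ether and close the tetrahydrofuran. This comes back to the route at 21.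

- **Baeyer–Villiger ring expansion (step 14, the proposed new step).** Peroxide may add in conjugate fashion to the unhindered methylidene, or the alkenyl carbon may migrate. The fallback uses known chemistry and sets out from 23. PhSO2Na and AcOH in EtOH add sulfinate to the enone and give the β-sulfonyl ketone F6, which is now a saturated ketone with a tertiary and a deactivated secondary α-carbon. The same bis(trimethylsilyl) peroxide/SnCl4–bis-sulfonamide conditions, which are established for saturated ketones in the presence of alkenes, give the sulfonyl lactone F7 by tertiary-alkyl migration. DBU in CH2Cl2 then eliminates benzenesulfinate (E1cB) to unveil the α-methylene lactone. This comes back to the route at 24.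

**Further compounds**

F1 | step 7 | {[(5R)-5-[(2E)-3-methyl-6-(triethylsilyloxy)hex-2-en-1-yl]-2-[(1R)-1-(triethylsilyloxy)pent-4-yn-1-yl]cyclohex-1-en-1-yl]oxy}trimethylsilane | C[Si](C)(C)OC1=C([C@H](O[Si](CC)(CC)CC)CCC#C)CC[C@H](C/C=C(\C)CCCO[Si](CC)(CC)CC)C1
F2 | step 7 | 1-(trimethylsilyloxy)bicyclo[4.1.0]heptane carrying the (1R)-1-(triethylsilyloxy)pent-4-yn-1-yl group at C6 and the (2E)-3-methyl-6-(triethylsilyloxy)hex-2-en-1-yl chain at C3, C7 methylene cis to that chain | C1[C@]2(O[Si](C)(C)C)C[C@@]2(CC[C@@H]1C/C=C(\C)CCCO[Si](CC)(CC)CC)[C@H](O[Si](CC)(CC)CC)CCC#C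
F3 | step 10 | (1R,3S,4S,11R,12R)-3,4-epoxy-7-hydroxy-4,12-dimethyl-8-methylidene-11-(triethylsilyloxy)bicyclo[10.2.2]hexadecan-16-one (C7 epimers) | C1C(=O)[C@]2(C)CC[C@@H]1C[C@@H]3O[C@@]3(C)CCC(O)C(=C)CC[C@H]2O[Si](CC)(CC)CC
F4 | step 10 | (1R,3S,4S,11R,12R)-3,4-epoxy-4,12-dimethyl-8-methylidene-11-(triethylsilyloxy)bicyclo[10.2.2]hexadecane-7,16-dione | C1C(=O)[C@]2(C)CC[C@@H]1C[C@@H]3O[C@@]3(C)CCC(=O)C(=C)CC[C@H]2O[Si](CC)(CC)CC
F5 | step 10 | (1R,3S,4S,7S,11R,12R)-3,4-epoxy-7-hydroxy-4,12-dimethyl-8-methylidene-11-(triethylsilyloxy)bicyclo[10.2.2]hexadecan-16-one | C1C(=O)[C@]2(C)CC[C@@H]1C[C@@H]3O[C@@]3(C)CC[C@H](O)C(=C)CC[C@H]2O[Si](CC)(CC)CC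
F6 | step 14 | (1R,3S,4R,7S,11R,12R)-4,7-epoxy-4,12-dimethyl-8-methylidene-16-oxo-15-[(phenylsulfonyl)methyl]bicyclo[10.2.2]hexadecane-3,11-diyl diacetate (C15 epimers) | O=S(=O)(CC1C(=O)[C@]2(C)CC[C@@H]1C[C@H](OC(C)=O)[C@@]1(C)CC[C@H](O1)C(=C)CC[C@H]2OC(C)=O)c1ccccc1
F7 | step 14 | 15,17-dihydro-17-(phenylsulfonyl)granosolide B (C15 epimers) | O=S(=O)(CC1C(=O)O[C@]2(C)CC[C@@H]1C[C@H](OC(C)=O)[C@@]1(C)CC[C@H](O1)C(=C)CC[C@H]2OC(C)=O)c1ccccc1
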